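**Retrosynthetic overview**

1. Target 15 ← 4,5,6-tribromoindole 10: both C–S bonds are made last, in one operation with methanesulfenyl chloride, first at C3 and then at C2 through a 3,3-bis-sulfide and 1,2-shift.
2. 10 ← N-Boc-4,5,6-tribromoindoline 8 (Boc removal, dehydrogenation of the five-membered ring) ← N-Boc-4,5,6,7-tetrabromoindoline 6 by carbamate-directed Br–Mg exchange and protonation at C7.
3. 6 ← cis-3a,7a-dihydro compound 5 (DDQ) ← tetrabromothiophene 1,1-dioxide 2 + N-Boc-2-pyrroline 3 by [4+2] cycloaddition and SO2 extrusion.
4. Feature on which the plan rests: benzo-ring carbons C4–C7, of which C4, C5 and C6 carry the contiguous bromines, are the four brominated carbons of 2, and the ring-fusion bond C3a–C7a is the enamide C=C of 3.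
5. Ring order: the five-membered nitrogen ring is bought in; the six-membered carbocycle is formed in step 2 and aromatised in step 3; the pyrrole ring is aromatised in step 6.

Key step: step 2

Assumption (remark on the chemistry): the target is achiral and the two stereocentres made in step 2 are destroyed in step 3, so 4 and 5 are carried as racemates (one enantiomer is drawn in the SMILES; the configuration of 4 at the sulfone bridge is left open because the bridge is lost).

**Route**

Step 1
Reactants: 1 2,3,4,5-tetrabromothiophene
Product: 2 2,3,4,5-tetrabromothiophene 1,1-dioxide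
Conditions: H2O2 (50% aq.), (CF3CO)2O, CH2Cl2, 0 °C → rt
Reagents that add atoms: trifluoroperacetic acid, OOC(=O)C(F)(F)F (made in the flask from hydrogen peroxide, OO, and trifluoroacetic anhydride, O=C(OC(=O)C(F)(F)F)C(F)(F)F)
Why: Sulfide-to-sulfone oxidation with a peracid; the electron-poor tetrahalothiophene needs the strongly electrophilic trifluoroperacetic acid, and the four bromines should stabilise the non-aromatic dioxide against dimerisation so that it can be isolated acid-free by crystallisation.

Step 2
Reactants: 2 2,3,4,5-tetrabromothiophene 1,1-dioxide; 3 tert-butyl 2,3-dihydro-1H-pyrrole-1-carboxylate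
Product: 5 tert-butyl cis-4,5,6,7-tetrabromo-2,3,3a,7a-tetrahydro-1H-indole-1-carboxylate (racemic; 3aR*,7aS*), via 4,7-sulfonyl-bridged cycloadduct 4 (not isolated)
Conditions: 3 (1.2 equiv), toluene, 20 → 60 °C, slow N2 sweep
Reagents that add atoms: none
Why: The electron-poor, non-aromatic diene 2 and the electron-rich enamide C4=C5 bond of 3 should undergo an inverse-electron-demand Diels–Alder reaction (asynchronous, the nucleophilic enamide β-carbon, the future C3a, bonding first to a sulfone α-carbon), and the strained 7-thiabicyclo[2.2.1]heptene 7,7-dioxide 4 then loses SO2 by cheletropic extrusion to leave the 1,3-cyclohexadiene. The closest known reaction type is the annulation of alkenes with tetrahalothiophene 1,1-dioxides, which gives tetrahalocyclohexadienes after loss of SO2. The six-membered carbocycle is closed by intermolecular [4+2] cycloaddition onto the existing five-membered ring (bonds C3a–C4 and C7–C7a); the sulfone bridge is the only other ring formed and it is lost again. C3a and C7a are set cis because the addition is suprafacial on a cis ring alkene, so only a cis fusion can form; the product is racemic and the endo/exo ratio in 4 does not matter because the bridge is extruded. No regioselectivity is needed since 2 is symmetric; the step needs chemoselectivity for cycloaddition over acid-induced enamide decomposition, and survival of the dihydro stage without loss of HBr or C7a–N cleavage to a ring-opened arene, which acid-free 2, a neutral non-polar medium, modest temperature and the poor leaving-group ability of the carbamate nitrogen should secure.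

Step 3
Reactants: 5 tert-butyl cis-4,5,6,7-tetrabromo-2,3,3a,7a-tetrahydro-1H-indole-1-carboxylate
Product: 6 tert-butyl 4,5,6,7-tetrabromo-2,3-dihydro-1H-indole-1-carboxylate
Conditions: DDQ (1.2 equiv), toluene, 60 °C
Reagents that add atoms: none
Why: DDQ dehydrogenation of a 1,3-cyclohexadiene: hydride abstraction from C7a–H (allylic to the diene and α to the carbamate nitrogen) gives an arenium-type cation that loses the C3a proton, so both stereocentres vanish, all four bromines are kept and the N-acyl indoline is not oxidised further.

Step 4
Reactants: 6 tert-butyl 4,5,6,7-tetrabromo-2,3-dihydro-1H-indole-1-carboxylate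
Product: 8 tert-butyl 4,5,6-tribromo-2,3-dihydro-1H-indole-1-carboxylate, via C7 arylmagnesium chloride 7 (not isolated)
Conditions: iPrMgCl·LiCl (1.05 equiv), THF, −40 °C; then MeOH, −40 °C → rt
Reagents that add atoms: none
Why: Directed bromine–magnesium exchange: the Boc carbonyl, which lies on the C7 side in N-Boc indolines, should pre-complex magnesium and chelate the C7 arylmagnesium, which is also stabilised by the ortho C6 bromine and by relief of the Boc/C7–Br strain, and cold protonation before any aryne formation then gives the C7–H arene.

Step 5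
Reactants: 8 tert-butyl 4,5,6-tribromo-2,3-dihydro-1H-indole-1-carboxylate
Product: 9 4,5,6-tribromo-2,3-dihydro-1H-indole
Conditions: CF3CO2H, CH2Cl2, 0 °C → rt; aq. NaHCO3 work-up
Reagents that add atoms: none
Why: Acidolysis of a tert-butyl carbamate (loss of the tert-butyl cation as isobutene, then decarboxylation), to which aryl bromides are inert.

Step 6
Reactants: 9 4,5,6-tribromo-2,3-dihydro-1H-indole
Product: 10 4,5,6-tribromo-1H-indole
Conditions: activated MnO2 (excess), CH2Cl2, rt
Reagents that add atoms: none
Why: Indoline-to-indole dehydrogenation with activated MnO2, which oxidises the N–H/C2–C3 unit of N-unsubstituted indolines to the aromatic pyrrole ring without touching aryl bromides.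

Step 7
Reactants: 10 4,5,6-tribromo-1H-indole; 11 dimethyl disulfide
Product: 15 4,5,6-tribromo-2,3-bis(methylsulfanyl)-1H-indole (target), via methanesulfenyl chloride 12 (not isolated), via 3-(methylsulfanyl)indole 13 (not isolated), via 3,3-bis(methylsulfanyl)indolenine 14 (not isolated)
Conditions: 11 (1.2 equiv), SO2Cl2 (1.2 equiv), CH2Cl2, −20 °C; added to 10 in two portions, −78 → 0 °C, then 0 °C → rt
Reagents that add atoms: none
Why: Twofold electrophilic sulfenylation of an indole by a sulfenyl chloride made by chlorinolysis of the disulfide: the first equivalent substitutes C3, the most nucleophilic position, the second attacks C3 of the 3-sulfide again to give the 3,3-bis-sulfide indoleninium ion, and one sulfur group then shifts to C2 through an episulfonium ion (Plancher-type 1,2-migration, helped here by relief of the C4–Br peri strain and by the HCl formed) before loss of the C2 proton restores the indole.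

**Compound list**

1 | 2,3,4,5-tetrabromothiophene | Brc1sc(Br)c(Br)c1Br | starting material
2 | 2,3,4,5-tetrabromothiophene 1,1-dioxide | O=S1(=O)C(Br)=C(Br)C(Br)=C1Br | intermediate
3 | tert-butyl 2,3-dihydro-1H-pyrrole-1-carboxylate | CC(C)(C)OC(=O)N1CCC=C1 | starting material
4 | tert-butyl 4,5,6,7-tetrabromo-4,7-sulfonyl-bridged 2,3,3a,4,7,7a-hexahydro-1H-indole-1-carboxylate (racemic, cis ring fusion, bridge configuration open) | CC(C)(C)OC(=O)N1CC[C@H]2[C@@H]1C1(Br)C(Br)=C(Br)C2(Br)S1(=O)=O | intermediate (not isolated)
5 | tert-butyl cis-4,5,6,7-tetrabromo-2,3,3a,7a-tetrahydro-1H-indole-1-carboxylate (racemic; 3aR*,7aS*) | CC(C)(C)OC(=O)N1CC[C@H]2[C@@H]1C(Br)=C(Br)C(Br)=C2Br | intermediate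
6 | tert-butyl 4,5,6,7-tetrabromo-2,3-dihydro-1H-indole-1-carboxylate | CC(C)(C)OC(=O)N1CCc2c(Br)c(Br)c(Br)c(Br)c21 | intermediate
7 | [4,5,6-tribromo-1-(tert-butoxycarbonyl)-2,3-dihydro-1H-indol-7-yl]magnesium chloride (LiCl complex) | CC(C)(C)OC(=O)N1CCc2c(Br)c(Br)c(Br)c([Mg]Cl)c21 | intermediate (not isolated)
8 | tert-butyl 4,5,6-tribromo-2,3-dihydro-1H-indole-1-carboxylate | CC(C)(C)OC(=O)N1CCc2c(Br)c(Br)c(Br)cc21 | intermediate
9 | 4,5,6-tribromo-2,3-dihydro-1H-indole | Brc1cc2NCCc2c(Br)c1Br | intermediate
10 | 4,5,6-tribromo-1H-indole | Brc1cc2[nH]ccc2c(Br)c1Br | intermediate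
11 | dimethyl disulfide | CSSC | starting material
12 | methanesulfenyl chloride | CSCl | intermediate (not isolated)
13 | 4,5,6-tribromo-3-(methylsulfanyl)-1H-indole | CSc1c[nH]c2cc(Br)c(Br)c(Br)c12 | intermediate (not isolated)
14 | 4,5,6-tribromo-3,3-bis(methylsulfanyl)-3H-indole | CSC1(SC)C=Nc2cc(Br)c(Br)c(Br)c21 | intermediate (not isolated)
15 | 4,5,6-tribromo-2,3-bis(methylsulfanyl)-1H-indole | CSc1[nH]c2cc(Br)c(Br)c(Br)c2c1SC | target

**Step count and risks**

Total step count: 7. Longest linear sequence: 7 steps (1 → 15); 3 and 11 enter as purchased materials.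

Steps most likely to fail:

1. Step 4. Magnesium may enter at C5 or C6, each flanked by two bromines, instead of the carbamate-flanked C7, or exchange may occur twice. Fallback: the organometallic differentiation is replaced by an electrophilic one that only nitrogen-activated positions can undergo. Setting out from 6, CF3CO2H in CH2Cl2 removes the Boc group to give 4,5,6,7-tetrabromo-2,3-dihydro-1H-indole F1. Heating F1 with aqueous HBr in acetic acid in the presence of Na2SO3 as bromine scavenger should remove, by ipso-protonation, only the bromines ortho and para to the amine nitrogen (C7 and C5), giving 4,6-dibromo-2,3-dihydro-1H-indole F2. Bromination of F2 with N-bromosuccinimide (1 equiv, DMF, −20 °C), which in indolines goes para to nitrogen, should put bromine back on C5, and the route is rejoined at 9.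

2. Step 2. The enamide may be consumed by acid-induced oligomerisation or by open-chain conjugate addition to 2, or the dihydro adduct may aromatise early by loss of HBr or by C7a–N cleavage. Fallback: the benzene ring is formed at the aromatic oxidation level with an alkyne and the five-membered ring is closed afterwards. Setting out from 2, cycloaddition with 4-bromobut-1-yne (xylene, 130 °C) and loss of SO2 should give 1,2,3,4-tetrabromo-5-(2-bromoethyl)benzene F3 directly. Nitration at the single free ring position (fuming HNO3, H2SO4) gives 1,2,3,4-tetrabromo-5-(2-bromoethyl)-6-nitrobenzene F4. Reduction (Fe powder, AcOH) gives 2,3,4,5-tetrabromo-6-(2-bromoethyl)aniline F5, which is closed by intramolecular N-alkylation (K2CO3, DMF, 80 °C) to 4,5,6,7-tetrabromo-2,3-dihydro-1H-indole F6 (the same structure as F1). N-Acylation (NaN(SiMe3)2, then Boc2O, THF) rejoins the route at 6.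

3. Step 7. The second sulfenylation may stall at the hindered, electron-poor 3-sulfide, go to nitrogen, or scramble the sulfide under the HCl formed. Fallback: the C2 sulfur is introduced by deprotonation and electrophilic quench instead of electrophilic substitution. Setting out from 10, only one equivalent of 12 (from 11 and SO2Cl2) is used at −78 → 0 °C so that the reaction stops at the 3-sulfide 13, which is isolated. Boc2O and 4-(dimethylamino)pyridine in MeCN then give tert-butyl 4,5,6-tribromo-3-(methylsulfanyl)-1H-indole-1-carboxylate F7. LiN(iPr)2 in THF at −78 °C, an amide base that deprotonates without bromine–lithium exchange, removes the C2 proton to give tert-butyl 4,5,6-tribromo-2-lithio-3-(methylsulfanyl)-1H-indole-1-carboxylate F8. Quenching F8 with dimethyl disulfide 11 gives tert-butyl 4,5,6-tribromo-2,3-bis(methylsulfanyl)-1H-indole-1-carboxylate F9. CF3CO2H in CH2Cl2 then removes the Boc group, and the route is rejoined at the target 15.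

**Further compounds**

F1 | step 4 | 4,5,6,7-tetrabromo-2,3-dihydro-1H-indole | Brc1c(Br)c(Br)c2NCCc2c1Br
F2 | step 4 | 4,6-dibromo-2,3-dihydro-1H-indole | Brc1cc(Br)c2CCNc2c1
F3 | step 2 | 1,2,3,4-tetrabromo-5-(2-bromoethyl)benzene | BrCCc1cc(Br)c(Br)c(Br)c1Br
F4 | step 2 | 1,2,3,4-tetrabromo-5-(2-bromoethyl)-6-nitrobenzene | BrCCc1c([N+](=O)[O-])c(Br)c(Br)c(Br)c1Br
F5 | step 2 | 2,3,4,5-tetrabromo-6-(2-bromoethyl)aniline | Nc1c(CCBr)c(Br)c(Br)c(Br)c1Br
F6 | step 2 | 4,5,6,7-tetrabromo-2,3-dihydro-1H-indole | Brc1c(Br)c(Br)c2NCCc2c1Br
F7 | step 7 | tert-butyl 4,5,6-tribromo-3-(methylsulfanyl)-1H-indole-1-carboxylate | CSc1cn(C(=O)OC(C)(C)C)c2cc(Br)c(Br)c(Br)c12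
F8 | step 7 | tert-butyl 4,5,6-tribromo-2-lithio-3-(methylsulfanyl)-1H-indole-1-carboxylate | [Li]c1c(SC)c2c(Br)c(Br)c(Br)cc2n1C(=O)OC(C)(C)C
F9 | step 7 | tert-butyl 4,5,6-tribromo-2,3-bis(methylsulfanyl)-1H-indole-1-carboxylate | CSc1c(SC)c2c(Br)c(Br)c(Br)cc2n1C(=O)OC(C)(C)C
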